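The cyclohexene is numbered C1 (bearing the C7 benzoyloxymethyl arm), C2 (vinylic CH) and C3–C6 (the four carbinol carbons, benzoate on C5). The feature exploited is that C3–C4–C5–C6–C1–C7, with the all-cis oxygens on C4, C5 and C6, is the intact carbon chain of D-allose, so only C2 has to be added. The route rests on closing the carbocycle between C2 and C3: a furanose lactol that already carries both benzoates and a (Z)-bromomethylidene group opens to its hydroxy aldehyde, and an intramolecular Nozaki–Hiyama–Kishi addition forms the ring, creates the C3 carbinol, frees O6 from the lactol and delivers the unprotected target in one operation.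

Key step: step 8

Remark: 1,2:5,6-di-O-isopropylidene-α-D-allofuranose is taken as a commercial starting material, and lactol 8 is an anomeric mixture, so its anomeric centre is left undefined in the SMILES.

Step 1
Reactants: 1 1,2:5,6-di-O-isopropylidene-α-D-allofuranose
Product: 2 3-O-benzoyl-1,2:5,6-di-O-isopropylidene-α-D-allofuranose
Conditions: BzCl, pyridine, DMAP (cat.), CH2Cl2, 0 °C to rt
Reagents that add atoms: benzoyl chloride, O=C(Cl)c1ccccc1
Why: DMAP-catalysed acylation of the only free hydroxyl (sugar O3, the future C5 benzoate) should proceed without touching any stereocentre.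

Step 2
Reactants: 2 3-O-benzoyl-1,2:5,6-di-O-isopropylidene-α-D-allofuranose
Product: 3 3-O-benzoyl-1,2-O-isopropylidene-α-D-allofuranose
Conditions: AcOH/H2O (7:3), rt
Reagents that add atoms: none
Why: Selective acid-catalysed acetal hydrolysis should remove the terminal 5,6-acetonide, which is cleaved much faster than the cis-fused anomeric 1,2-acetonide, while the benzoate is stable to aqueous acetic acid.

Step 3
Reactants: 3 3-O-benzoyl-1,2-O-isopropylidene-α-D-allofuranose
Product: 4 3,6-di-O-benzoyl-1,2-O-isopropylidene-α-D-allofuranose
Conditions: BzCl (1.05 equiv), pyridine, CH2Cl2, –40 to –20 °C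
Reagents that add atoms: benzoyl chloride, O=C(Cl)c1ccccc1
Why: Regioselective acylation should take the primary 6-OH (the future C7 benzoate) in preference to the hindered secondary 5-OH at low temperature.

Step 4
Reactants: 4 3,6-di-O-benzoyl-1,2-O-isopropylidene-α-D-allofuranose
Product: 5 3,6-di-O-benzoyl-1,2-O-isopropylidene-α-D-ribo-hexofuranos-5-ulose
Conditions: Dess–Martin periodinane, CH2Cl2, 0 °C to rt
Reagents that add atoms: none
Why: Dess–Martin oxidation of the single free secondary alcohol should give the 5-ketone under base-free conditions, which avoids β-elimination of the C3 benzoate.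

Step 5
Reactants: 5 3,6-di-O-benzoyl-1,2-O-isopropylidene-α-D-ribo-hexofuranos-5-ulose
Product: 6 3,6-di-O-benzoyl-5-deoxy-5-C-(dibromomethylidene)-1,2-O-isopropylidene-α-D-ribo-hexofuranose
Conditions: CBr4, PPh3, Zn dust, CH2Cl2, rt (ylide preformed), then 5, rt to 40 °C
Reagents that add atoms: carbon tetrabromide, BrC(Br)(Br)Br
Why: Ramirez (Corey–Fuchs-type) dibromoolefination with the weakly basic ylide Ph3P=CBr2 should convert the activated, doubly α-oxygenated ketone into the gem-dibromoalkene, adding the missing carbon C2 with no geometric isomerism and no strong base.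

Step 6
Reactants: 6 3,6-di-O-benzoyl-5-deoxy-5-C-(dibromomethylidene)-1,2-O-isopropylidene-α-D-ribo-hexofuranose
Product: 7 3,6-di-O-benzoyl-5-C-[(Z)-bromomethylidene]-5-deoxy-1,2-O-isopropylidene-α-D-ribo-hexofuranose
Conditions: Bu3SnH (1.1 equiv), Pd(PPh3)4 (5 mol %), toluene, rt
Reagents that add atoms: none
Why: In this palladium-catalysed stereoselective hydrogenolysis of a 1,1-dibromoalkene, zerovalent palladium should insert into the less hindered C–Br bond (cis to the CH2OBz arm, trans to the branched furanose carbon) and tin hydride then replaces that bromine with retention, leaving bromine cis to the ring carbon (Z).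

Step 7
Reactants: 7 3,6-di-O-benzoyl-5-C-[(Z)-bromomethylidene]-5-deoxy-1,2-O-isopropylidene-α-D-ribo-hexofuranose
Product: 8 3,6-di-O-benzoyl-5-C-[(Z)-bromomethylidene]-5-deoxy-D-ribo-hexofuranose
Conditions: TFA/H2O (9:1), 0 °C
Reagents that add atoms: none
Why: Acid-catalysed hydrolysis of the anomeric 1,2-acetonide should unmask the aldehyde as its furanose hemiacetal (the only ring form possible, since sugar C5 bears no oxygen), with benzoates and the alkenyl bromide stable to cold aqueous acid.

Step 8
Reactants: 8 3,6-di-O-benzoyl-5-C-[(Z)-bromomethylidene]-5-deoxy-D-ribo-hexofuranose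
Product: 11 [(3S,4S,5R,6R)-5-(benzoyloxy)-3,4,6-trihydroxycyclohex-1-en-1-yl]methyl benzoate, via open-chain hydroxy aldehyde 9 (not isolated), via alkenylchromium dichloride 10 (not isolated)
Conditions: CrCl2 (6 equiv), NiCl2 (5 mol %), degassed DMSO, rt; aqueous EDTA work-up
Reagents that add atoms: none
Why: Ring–chain tautomerism of lactol 8 releases hydroxy aldehyde 9, zerovalent nickel (formed from NiCl2 by CrCl2) inserts into the alkenyl C–Br bond with retention, and transmetalation to trivalent chromium gives alkenylchromium 10, whose C2 adds to the C3 carbonyl. The closest known reaction type is the intramolecular Nozaki–Hiyama–Kishi alkenylation of an aldehyde, chosen because organochromium reagents tolerate free hydroxyls, benzoates and an α-oxygenated aldehyde. The six-membered carbocycle closes by a 6-exo-trig attack of C2 on the carbonyl carbon C3 with the C1=C2 bond endocyclic, which only the Z bromide fixed in step 6 can do. The new C3 stereocentre is controlled by the ring substituents: in the half-chair transition state O6 should be pseudoaxial (A(1,2) strain with the C7 arm), which puts the C5 benzoate equatorial and O4 axial, and the chromium-bound carbonyl oxygen should take the pseudoequatorial site, gauche to O4 and able to be bridged to it by chromium, that is cis to O4, O5 and O6. The step needs this facial selectivity at C3 and chemoselective activation of the sp2 C–Br bond beside two benzoates and free OH groups; the first rests on the conformational and chelation bias just named and is the least certain point of the route, the second on the preference of nickel for the alkenyl bromide and the low basicity of the alkenylchromium. Because the furanose oxygen becomes the free C6 hydroxyl on opening, the cyclisation should deliver 11 without any deprotection.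

Compound list
1 | 1,2:5,6-di-O-isopropylidene-α-D-allofuranose (3-OH free, cis to the 1,2-acetonide) | O1[C@@H]2OC(C)(C)O[C@@H]2[C@H](O)[C@H]1[C@H]1COC(C)(C)O1 | starting material
2 | 3-O-benzoyl-1,2:5,6-di-O-isopropylidene-α-D-allofuranose | O1[C@@H]2OC(C)(C)O[C@@H]2[C@H](OC(=O)c2ccccc2)[C@H]1[C@H]1COC(C)(C)O1 | intermediate
3 | 3-O-benzoyl-1,2-O-isopropylidene-α-D-allofuranose (5,6-diol) | O1[C@@H]2OC(C)(C)O[C@@H]2[C@H](OC(=O)c2ccccc2)[C@H]1[C@H](O)CO | intermediate
4 | 3,6-di-O-benzoyl-1,2-O-isopropylidene-α-D-allofuranose (5-OH free) | O1[C@@H]2OC(C)(C)O[C@@H]2[C@H](OC(=O)c2ccccc2)[C@H]1[C@H](O)COC(=O)c1ccccc1 | intermediate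
5 | 3,6-di-O-benzoyl-1,2-O-isopropylidene-α-D-ribo-hexofuranos-5-ulose | O1[C@@H]2OC(C)(C)O[C@@H]2[C@H](OC(=O)c2ccccc2)[C@H]1C(=O)COC(=O)c1ccccc1 | intermediate
6 | 3,6-di-O-benzoyl-5-deoxy-5-C-(dibromomethylidene)-1,2-O-isopropylidene-α-D-ribo-hexofuranose | O1[C@@H]2OC(C)(C)O[C@@H]2[C@H](OC(=O)c2ccccc2)[C@H]1C(=C(Br)Br)COC(=O)c1ccccc1 | intermediate
7 | 3,6-di-O-benzoyl-5-C-[(Z)-bromomethylidene]-5-deoxy-1,2-O-isopropylidene-α-D-ribo-hexofuranose (Br cis to sugar C4) | O1[C@@H]2OC(C)(C)O[C@@H]2[C@H](OC(=O)c2ccccc2)[C@H]1/C(=C\Br)COC(=O)c1ccccc1 | intermediate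
8 | 3,6-di-O-benzoyl-5-C-[(Z)-bromomethylidene]-5-deoxy-D-ribo-hexofuranose (lactol, anomeric mixture, 2-OH free) | O1C(O)[C@H](O)[C@H](OC(=O)c2ccccc2)[C@H]1/C(=C\Br)COC(=O)c1ccccc1 | intermediate
9 | 3,6-di-O-benzoyl-5-C-[(Z)-bromomethylidene]-5-deoxy-aldehydo-D-ribo-hexose (open-chain form of 8) | O=C[C@H](O)[C@H](OC(=O)c1ccccc1)[C@H](O)/C(=C\Br)COC(=O)c1ccccc1 | intermediate
10 | (Z)-alkenylchromium dichloride derived from 9 (CrCl2 in place of Br, same geometry) | O=C[C@H](O)[C@H](OC(=O)c1ccccc1)[C@H](O)/C(=C\[Cr](Cl)Cl)COC(=O)c1ccccc1 | intermediate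
11 | [(3S,4S,5R,6R)-5-(benzoyloxy)-3,4,6-trihydroxycyclohex-1-en-1-yl]methyl benzoate (all four ring oxygens cis) | O=C(OCC1=C[C@H](O)[C@H](O)[C@H](OC(=O)c2ccccc2)[C@@H]1O)c1ccccc1 | target

Total step count: 8. Longest linear sequence: 8 steps (1 to 11).

Steps most likely to fail

Step 8. The C2–C3 bond formation may proceed with insufficient facial discrimination at the aldehyde carbon, so that attack on the wrong face gives the 3,4-trans arrangement. The fallback sets out from 8 and comes back at 11. The cyclisation is run as in step 8 and the C3 epimer [(3R,4S,5R,6R)-5-(benzoyloxy)-3,4,6-trihydroxycyclohex-1-en-1-yl]methyl benzoate F1 is separated. Phenylboronic acid (toluene, azeotropic removal of water) should bridge its cis-1,3-diol O4/O6 to give the 4,6-O-phenylboronate F2, in which only the C3 hydroxyl is free. Dess–Martin oxidation gives the bicyclic enone boronate F3. Luche reduction (NaBH4, CeCl3·7H2O, MeOH, –78 °C) should deliver hydride to the face opposite the diaxial boronate bridge and the axial C4–O bond, giving the all-cis alcohol as its boronate F4. Exchange with pinacol releases 11. The C3 configuration is then set by hydride reduction of a rigid enone and not in the C–C bond formation.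

Step 6. Site selectivity in the oxidative addition of zerovalent palladium may be lost, so that both C–Br bonds are reduced and both geometric isomers form. The fallback sets out from 6 and comes back at 7. It replaces kinetic differentiation by equilibration: 7 is separated from the (E)-bromomethylidene isomer F5. F5 is then isomerised by reversible bromine-atom addition and loss (catalytic Br2, visible light, CH2Cl2), and the re-equilibrated mixture is separated again, so that the material converges on 7.

Step 5. Olefination of the hindered ketone by the weakly nucleophilic dibromomethylene ylide may be slow, which lets enolisation and β-elimination of the C3 benzoate compete. The fallback sets out from 5 and comes back at 7, bypassing 6. The more nucleophilic ylide Ph3P=CHBr (from (bromomethyl)triphenylphosphonium bromide and KOtBu, THF, –78 °C) should react in a Wittig bromomethylenation at low temperature and place the halogen cis to the bulkier furanose substituent in the kinetically formed oxaphosphetane. Any minor geometric isomer is removed by chromatography. This fallback makes no new compound (F0).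

Further compounds
F1 | step 8 | [(3R,4S,5R,6R)-5-(benzoyloxy)-3,4,6-trihydroxycyclohex-1-en-1-yl]methyl benzoate (C3 epimer of 11) | O=C(OCC1=C[C@@H](O)[C@H](O)[C@H](OC(=O)c2ccccc2)[C@@H]1O)c1ccccc1
F2 | step 8 | 4,6-O-phenylboronate of F1 (O4 and O6 bridged by B–Ph, C3–OH free) | O=C(OCC1=C[C@@H](O)[C@@H]2OB(c3ccccc3)O[C@H]1[C@H]2OC(=O)c1ccccc1)c1ccccc1
F3 | step 8 | 4,6-O-phenylboronate of the C3 ketone (bicyclic enone) | O=C(OCC1=CC(=O)[C@@H]2OB(c3ccccc3)O[C@H]1[C@H]2OC(=O)c1ccccc1)c1ccccc1
F4 | step 8 | 4,6-O-phenylboronate of 11 | O=C(OCC1=C[C@H](O)[C@@H]2OB(c3ccccc3)O[C@H]1[C@H]2OC(=O)c1ccccc1)c1ccccc1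
F5 | step 6 | 3,6-di-O-benzoyl-5-C-[(E)-bromomethylidene]-5-deoxy-1,2-O-isopropylidene-α-D-ribo-hexofuranose (geometric isomer of 7) | O1[C@@H]2OC(C)(C)O[C@@H]2[C@H](OC(=O)c2ccccc2)[C@H]1/C(=C/Br)COC(=O)c1ccccc1
F0 | step 5 | none | none
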